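**Plan**
Cuts: the bridge CH2 is traced back to a diaryl ketone. Next the four ketal C–O bonds are cut (each ketal carbon to its tetrahydrofuran oxygen and to its chromene oxygen). Then follow the two central-ring aryl–CH2 bonds, the aryl–C(=O) bond, and last the aryl–CH2 and O–CH bonds of the dihydrobenzofuran.
Enabling feature: each tetrahydrofuro[2,3-b]chromene unit is the mixed ketal of one methyl ketone carbon (C9a) with a primary alcohol oxygen (O1) and a phenol oxygen (O9). Its ring-fusion CH (C3a) is the enolisable α carbon of that ketone, whereas the methyl-bearing C3 beside it cannot epimerise.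
Forward order: the dihydrofuran ring of the benzofuran comes first (bromophenol plus isoprene), then the benzophenone by aryllithium acylation, then both arms by twofold conjugate addition. Two tetrahydrofuran and two dihydropyran rings then close in one acid operation, and the bridge C=O is finally taken to CH2.
Stereochemistry: benzofuran C2 (S) comes from a chiral palladium catalyst and both C3 centres (R) from (S)-Roche ester. Both C3a and both C9a centres (R) arise by thermodynamic relay from C3 under equilibrating acid.
Regiochemistry: the angular fusion follows from the hydrogen bond between the diaryl ketone and one ortho phenol, so the bridge stays at the ketone level until the ketals are in place.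

Key step: step 10

Locants: on the central ring, C1 carries the bridge carbon, the oxygens sit on C2, C4 and C6, and the arms sit on C3 and C5. Within an arm, furo[2,3-b]chromene numbering applies: O1, C2H2, C3H(CH3), C3a-H, C4H2, O9, C9a(CH3).
Assumption: the open-chain drawings of the ketalisation precursor and of its desilylated form stand for mixtures with their chromanol or furanose hemiketals and for all epimers at the acetyl-bearing CH, all of which feed the same acid equilibrium.

**Step 1**
Reactants: 1 methyl 3-bromo-4-hydroxybenzoate; 2 isoprene (2-methylbuta-1,3-diene)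
Product: 3 methyl (2S)-2-(prop-1-en-2-yl)-2,3-dihydro-1-benzofuran-5-carboxylate
Conditions: Pd2(dba)3·CHCl3 (2.5 mol %), chiral sulfinamide–monophosphine ligand (TY-Phos type, antipode giving 2S), PhONa, 2 (3 equiv), CH2Cl2, 40 °C, sealed vessel
Reagents that add atoms: none
Why: This is the enantioselective Larock-type heteroannulation (Heck/Tsuji–Trost cascade) established for o-bromophenols and 1,3-dienes, in which the arylpalladium species adds to the unsubstituted vinyl terminus of isoprene, the phenoxide closes the five-membered ring at the adjacent π-allyl terminus, and the chiral ligand selects the face so that C2 is set as S.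

**Step 2**
Reactants: 4 phloroglucinol (benzene-1,3,5-triol)
Product: 5 1,3,5-tris(methoxymethoxy)benzene
Conditions: NaH (3.6 equiv), MOMCl (3.6 equiv), DMF, 0 °C → rt
Reagents that add atoms: chloromethyl methyl ether (MOMCl), COCCl
Why: Williamson-type O-alkylation of the tris-phenoxide with the hard electrophile MOMCl gives the tris-acetal, which protects the phenols and supplies the directing groups for the next step.

**Step 3**
Reactants: 5 1,3,5-tris(methoxymethoxy)benzene; 3 methyl (2S)-2-(prop-1-en-2-yl)-2,3-dihydro-1-benzofuran-5-carboxylate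
Product: 7 [(2S)-2-(prop-1-en-2-yl)-2,3-dihydro-1-benzofuran-5-yl][2,4,6-tris(methoxymethoxy)phenyl]methanone, via aryllithium 6 (not isolated)
Conditions: n-BuLi (1.05 equiv), THF, 0 °C, 1 h; then 3, −78 → 0 °C; H2O quench
Reagents that add atoms: none
Why: Directed ortho-lithiation between two OMOM groups followed by nucleophilic acyl substitution at the methyl ester should stop at the ketone, because a diaryl ketone with two ortho alkoxy groups is too shielded for a second addition of the equally hindered aryllithium, and the C2 stereocentre is not touched at low temperature.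

**Step 4**
Reactants: 7 [(2S)-2-(prop-1-en-2-yl)-2,3-dihydro-1-benzofuran-5-yl][2,4,6-tris(methoxymethoxy)phenyl]methanone
Product: 8 [(2S)-2-(prop-1-en-2-yl)-2,3-dihydro-1-benzofuran-5-yl](2,4,6-trihydroxyphenyl)methanone
Conditions: conc. HCl (cat.), MeOH, rt → 40 °C
Reagents that add atoms: none
Why: Acid-catalysed transacetalisation to methanol removes phenolic MOM groups (the two next to the carbonyl fastest) under conditions that prenyl-type alkenes on phenolic substrates are known to survive, so the isopropenyl group and the allylic aryl ether should stay intact.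

**Step 5**
Reactants: 9 methyl (S)-3-hydroxy-2-methylpropanoate (Roche ester)
Product: 10 methyl (2S)-3-(tert-butyldimethylsilyloxy)-2-methylpropanoate
Conditions: TBSCl, imidazole, CH2Cl2, 0 °C → rt
Reagents that add atoms: tert-butyldimethylsilyl chloride (TBSCl), CC(C)(C)[Si](C)(C)Cl
Why: Imidazole-promoted silylation of the primary alcohol is a standard protection and leaves the α stereocentre of the ester untouched.

**Step 6**
Reactants: 10 methyl (2S)-3-(tert-butyldimethylsilyloxy)-2-methylpropanoate
Product: 12 (3S)-4-(tert-butyldimethylsilyloxy)-3-methylbutan-2-one, via Weinreb amide 11 (not isolated)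
Conditions: MeNHOMe·HCl (1.5 equiv), MeMgCl (3.0 equiv), THF, −20 °C; then MeMgCl (2.0 equiv), 0 °C; aq. NH4Cl
Reagents that add atoms: methylmagnesium chloride, C[Mg]Cl
Why: In this telescoped Weinreb ketone synthesis the chloromagnesium amide made from the first charge of MeMgCl converts the ester into amide 11 and the second charge adds once to give a chelated tetrahedral adduct that releases the ketone only on quench, so neither over-addition nor epimerisation of the α centre is expected.

**Step 7**
Reactants: 12 (3S)-4-(tert-butyldimethylsilyloxy)-3-methylbutan-2-one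
Product: 14 (3S)-4-(tert-butyldimethylsilyloxy)-3-methylbut-1-en-2-yl trifluoromethanesulfonate, via potassium enolate 13 (not isolated)
Conditions: KN(SiMe3)2 (1.1 equiv), THF, −78 °C (ketone added to base); then PhNTf2, −78 → 0 °C
Reagents that add atoms: N-phenylbis(trifluoromethanesulfonimide) (PhNTf2), O=S(=O)(N(c1ccccc1)S(=O)(=O)C(F)(F)F)C(F)(F)F
Why: Kinetic deprotonation with a bulky amide base at low temperature takes place at the methyl group and O-triflation of enolate 13 fixes the 1,1-disubstituted alkene, so the tertiary α stereocentre is never enolised.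

**Step 8**
Reactants: 14 (3S)-4-(tert-butyldimethylsilyloxy)-3-methylbut-1-en-2-yl trifluoromethanesulfonate
Product: 16 (4R)-5-(tert-butyldimethylsilyloxy)-4-methyl-3-methylidenepentan-2-one, via 2-ethoxydiene 15 (not isolated)
Conditions: tributyl(1-ethoxyvinyl)stannane, Pd(PPh3)4 (5 mol %), LiCl (3 equiv), THF, 65 °C; then 5 % aq. oxalic acid, THF, 0 °C; product kept cold with a trace of BHT and used at once
Reagents that add atoms: tributyl(1-ethoxyvinyl)stannane, CCCC[Sn](CCCC)(CCCC)C(=C)OCC; water, O
Why: Stille coupling of an alkenyl triflate with an α-alkoxyvinylstannane under zerovalent palladium and LiCl gives 2-ethoxydiene 15, whose enol ether is hydrolysed by weak aqueous acid much faster than a primary TBS ether, which unmasks the acetyl group next to the methylene carbon (the descriptor changes from S to R by priority only).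

**Step 9**
Reactants: 8 [(2S)-2-(prop-1-en-2-yl)-2,3-dihydro-1-benzofuran-5-yl](2,4,6-trihydroxyphenyl)methanone; 16 (4R)-5-(tert-butyldimethylsilyloxy)-4-methyl-3-methylidenepentan-2-one (2.4 equiv)
Product: 18 [3,5-bis[(3R)-2-acetyl-4-(tert-butyldimethylsilyloxy)-3-methylbutyl]-2,4,6-trihydroxyphenyl][(2S)-2-(prop-1-en-2-yl)-2,3-dihydro-1-benzofuran-5-yl]methanone (acetyl-bearing CH centres unset), via mono-adduct 17 (not isolated)
Conditions: iPr2NEt (1 equiv), MeCN, rt → 40 °C, 16 added in portions, BHT (trace)
Reagents that add atoms: none
Why: Twofold C-selective Michael addition (Friedel–Crafts-type conjugate addition) of an acylphloroglucinol phenoxide to an enone is a known way to alkylate both free ring carbons, O-adducts revert under the basic conditions, only C3 and C5 of the central ring are available, and the two new α centres are left unset on purpose.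

**Step 10**
Reactants: 18 [3,5-bis[(3R)-2-acetyl-4-(tert-butyldimethylsilyloxy)-3-methylbutyl]-2,4,6-trihydroxyphenyl][(2S)-2-(prop-1-en-2-yl)-2,3-dihydro-1-benzofuran-5-yl]methanone
Product: 20 angular bis-ketal ketone (bridge C=O analogue of the target; free OH on C2; arms on C3/C4-O plus C5/C6-O; each arm 3R 3aR 9aR; benzofuran C2 S), via diol 19 (not isolated)
Conditions: p-TsOH·H2O (0.3 equiv), MeCN–H2O 20:1, rt; then solvent switch to CH2Cl2, MgSO4, rt, held until the isomer distribution no longer changes
Reagents that add atoms: none
Why: Acid first hydrolyses the two primary silyl ethers to diol 19, each freed alcohol adds to its methyl ketone to give a cyclic hemiketal, loss of water gives a 2-methyl oxocarbenium ion and a flanking phenol captures it, which is the acid-catalysed bicycloketalisation known for γ-hydroxy ketones that carry an o-hydroxybenzyl group on the α carbon. Each tetrahydrofuran ring closes 5-exo-trig (alcohol O onto C=O) and each dihydropyran ring closes 6-exo-trig (phenol O onto the C=O+ carbon), and the short tether allows only the cis ring fusion, so C9a is tied to C3a in each arm. C3a is corrected by reversible loss of its proton from the oxocarbenium ion to give the 4,5-dihydrofuran enol ether and reprotonation, so both arms should drain into the isomer in which the fixed (R)-C3 methyl group lies on the convex face, trans to the benzylic C4H2, which is the 3R,3aR,9aR series. The step needs regiocontrol (angular against linear use of the three phenols), supplied by the diaryl ketone, which holds one ortho phenol in a six-membered hydrogen bond that only the angular bis-ketal keeps; the two conceivable angular closures are one and the same compound because the arms are identical. It also needs chemoselectivity over the isopropenyl group and the allylic aryl ether, which is expected because ionising an aryloxy ketal takes far weaker acid than protonating a 1,1-disubstituted alkene. Minor isomers can be returned to the same conditions, since every C–O bond formed is reversible.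

**Step 11**
Reactants: 20 angular bis-ketal ketone
Product: 21 ethyl carbonate of 20 (OCO2Et on C2 of the central ring; all stereocentres as in 20)
Conditions: ClCO2Et (1.5 equiv), Et3N (2 equiv), THF, 0 °C
Reagents that add atoms: ethyl chloroformate, CCOC(=O)Cl
Why: O-Acylation of the only free phenol with ethyl chloroformate under amine base is the standard activation of chelated o-acylphenols and touches neither the ketals nor any stereocentre.

**Step 12**
Reactants: 21 ethyl carbonate of 20
Product: 24 CNP0131395.1 (target; bridge CH2; each arm 3R 3aR 9aR; benzofuran C2 S), via carbinol 22 (not isolated), via o-quinone methide 23 (not isolated)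
Conditions: NaBH4 (5 equiv), THF–H2O 4:1, 0 °C → rt
Reagents that add atoms: none
Why: This is the known borohydride deoxygenation of o-(alkoxycarbonyloxy)aryl ketones, in which hydride gives carbinol 22, the carbonate shifts to the benzylic oxygen and leaves with formation of o-quinone methide 23, and a second hydride adds to its exocyclic carbon, all under basic conditions that ketals, alkene and stereocentres tolerate.

**Compound list**
1 | methyl 3-bromo-4-hydroxybenzoate | COC(=O)c1ccc(O)c(Br)c1 | starting material
2 | isoprene (2-methylbuta-1,3-diene) | C=CC(C)=C | starting material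
3 | methyl (2S)-2-(prop-1-en-2-yl)-2,3-dihydro-1-benzofuran-5-carboxylate | C=C(C)[C@@H]1Cc2cc(C(=O)OC)ccc2O1 | intermediate
4 | phloroglucinol (benzene-1,3,5-triol) | Oc1cc(O)cc(O)c1 | starting material
5 | 1,3,5-tris(methoxymethoxy)benzene | COCOc1cc(OCOC)cc(OCOC)c1 | intermediate
6 | 2,4,6-tris(methoxymethoxy)phenyllithium | [Li]c1c(OCOC)cc(OCOC)cc1OCOC | intermediate
7 | [(2S)-2-(prop-1-en-2-yl)-2,3-dihydro-1-benzofuran-5-yl][2,4,6-tris(methoxymethoxy)phenyl]methanone | C=C(C)[C@@H]1Cc2cc(C(=O)c3c(OCOC)cc(OCOC)cc3OCOC)ccc2O1 | intermediate
8 | [(2S)-2-(prop-1-en-2-yl)-2,3-dihydro-1-benzofuran-5-yl](2,4,6-trihydroxyphenyl)methanone | C=C(C)[C@@H]1Cc2cc(C(=O)c3c(O)cc(O)cc3O)ccc2O1 | intermediate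
9 | methyl (S)-3-hydroxy-2-methylpropanoate (Roche ester) | OC[C@H](C)C(=O)OC | starting material
10 | methyl (2S)-3-(tert-butyldimethylsilyloxy)-2-methylpropanoate | CC(C)(C)[Si](C)(C)OC[C@H](C)C(=O)OC | intermediate
11 | (2S)-3-(tert-butyldimethylsilyloxy)-N-methoxy-N,2-dimethylpropanamide | CC(C)(C)[Si](C)(C)OC[C@H](C)C(=O)N(C)OC | intermediate
12 | (3S)-4-(tert-butyldimethylsilyloxy)-3-methylbutan-2-one | CC(C)(C)[Si](C)(C)OC[C@H](C)C(C)=O | intermediate
13 | potassium (3S)-4-(tert-butyldimethylsilyloxy)-3-methylbut-1-en-2-olate | CC(C)(C)[Si](C)(C)OC[C@H](C)C(=C)[O-].[K+] | intermediate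
14 | (3S)-4-(tert-butyldimethylsilyloxy)-3-methylbut-1-en-2-yl trifluoromethanesulfonate | CC(C)(C)[Si](C)(C)OC[C@H](C)C(=C)OS(=O)(=O)C(F)(F)F | intermediate
15 | tert-butyl{[(2R)-4-ethoxy-2-methyl-3-methylidenepent-4-en-1-yl]oxy}dimethylsilane | CC(C)(C)[Si](C)(C)OC[C@H](C)C(=C)C(=C)OCC | intermediate
16 | (4R)-5-(tert-butyldimethylsilyloxy)-4-methyl-3-methylidenepentan-2-one | CC(C)(C)[Si](C)(C)OC[C@H](C)C(=C)C(C)=O | intermediate
17 | [3-[(3R)-2-acetyl-4-(tert-butyldimethylsilyloxy)-3-methylbutyl]-2,4,6-trihydroxyphenyl][(2S)-2-(prop-1-en-2-yl)-2,3-dihydro-1-benzofuran-5-yl]methanone, acetyl-bearing CH unset | C=C(C)[C@@H]1Cc2cc(C(=O)c3c(O)cc(O)c(CC(C(C)=O)[C@@H](C)CO[Si](C)(C)C(C)(C)C)c3O)ccc2O1 | intermediate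
18 | [3,5-bis[(3R)-2-acetyl-4-(tert-butyldimethylsilyloxy)-3-methylbutyl]-2,4,6-trihydroxyphenyl][(2S)-2-(prop-1-en-2-yl)-2,3-dihydro-1-benzofuran-5-yl]methanone, both acetyl-bearing CH centres unset | C=C(C)[C@@H]1Cc2cc(C(=O)c3c(O)c(CC(C(C)=O)[C@@H](C)CO[Si](C)(C)C(C)(C)C)c(O)c(CC(C(C)=O)[C@@H](C)CO[Si](C)(C)C(C)(C)C)c3O)ccc2O1 | intermediate
19 | [3,5-bis[(3R)-2-acetyl-4-hydroxy-3-methylbutyl]-2,4,6-trihydroxyphenyl][(2S)-2-(prop-1-en-2-yl)-2,3-dihydro-1-benzofuran-5-yl]methanone, both acetyl-bearing CH centres unset | C=C(C)[C@@H]1Cc2cc(C(=O)c3c(O)c(CC(C(C)=O)[C@@H](C)CO)c(O)c(CC(C(C)=O)[C@@H](C)CO)c3O)ccc2O1 | intermediate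
20 | angular bis-ketal ketone: central ring with C1 (2S)-2-(prop-1-en-2-yl)-2,3-dihydro-1-benzofuran-5-carbonyl, C2 free chelated OH, one (3R,3aR,9aR)-3,9a-dimethyltetrahydrofuro[2,3-b]chromene arm across C3(CH2)/C4(O) and a second across C5(CH2)/C6(O) | C=C(C)[C@@H]1Cc2cc(C(=O)c3c(O)c4c(c5c3O[C@@]3(C)OC[C@H](C)[C@H]3C5)O[C@@]3(C)OC[C@H](C)[C@H]3C4)ccc2O1 | intermediate
21 | ethyl carbonate of 20 (OCO2Et in place of the C2 OH) | C=C(C)[C@@H]1Cc2cc(C(=O)c3c(OC(=O)OCC)c4c(c5c3O[C@@]3(C)OC[C@H](C)[C@H]3C5)O[C@@]3(C)OC[C@H](C)[C@H]3C4)ccc2O1 | intermediate
22 | diarylcarbinol from 21 (bridge CHOH, configuration unset, C2 OCO2Et) | C=C(C)[C@@H]1Cc2cc(C(O)c3c(OC(=O)OCC)c4c(c5c3O[C@@]3(C)OC[C@H](C)[C@H]3C5)O[C@@]3(C)OC[C@H](C)[C@H]3C4)ccc2O1 | intermediate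
23 | o-quinone methide (central ring C2 carbonyl, C1 exocyclic =CH-aryl, alkene geometry unset) | C=C(C)[C@@H]1Cc2cc(C=C3C(=O)C4=C(C5=C3O[C@@]3(C)OC[C@H](C)[C@H]3C5)O[C@@]3(C)OC[C@H](C)[C@H]3C4)ccc2O1 | intermediate
24 | CNP0131395.1: as 20 with the bridge C=O replaced by CH2 (both arms 3R,3aR,9aR; benzofuran C2 S) | C=C(C)[C@@H]1Cc2cc(Cc3c(O)c4c(c5c3O[C@@]3(C)OC[C@H](C)[C@H]3C5)O[C@@]3(C)OC[C@H](C)[C@H]3C4)ccc2O1 | target

**Step count**
Total steps: 12. Longest linear sequence: 8 (steps 5–12, from Roche ester 9).

**Steps most likely to fail**

Step 10. The equilibration may stop short. Slow proton exchange at C3a would leave epimeric arms, and the simultaneous competition of both arms for the C4 phenol could leave linear isomer in the mixture. The fallback builds the arms one after the other.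
- It sets out from 8, which is treated with only one equivalent of 16 under the conditions of step 9 so that mono-adduct 17 can be isolated.
- Acid as in step 10 should close this single arm onto the non-chelated C4 phenol, the preference known for 3-alkylated 2,4-dihydroxyaryl ketones. This gives mono-ketal ketone F1, which can be purified to one diastereomer.
- The last free ring CH (C5) then adds to a second equivalent of 16 to give mono-ketal silyloxy ketone F2.
- The new arm of F2 has only the C6 phenol beside it, so acid closure can lead only to the angular array, and the route is rejoined at 20.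

Step 9. Self-reaction of the α-methylene ketone (hetero-Diels–Alder dimerisation, base-induced oligomerisation) may outrun C-alkylation. The second addition may also stall once the first arm rests as a hemiketal. The fallback is a base-free cascade with the unprotected arm.
- It sets out from 16, which HF·pyridine in THF converts into hydroxy enone F3.
- F3 (2.4 equiv) and 8 are heated together in toluene without base. This is the uncatalysed Michael addition known for this type of hydroxy enone with resorcinol-type aryl ketones.
- The adduct is diol 19, where the route is rejoined, and it is carried through the second stage of step 10.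

Step 12. Hydride delivery to the doubly ortho-substituted, electron-rich diaryl ketone may be slower than cleavage of the aryl carbonate by borohydride or hydroxide, which would only regenerate the free phenol. The fallback separates the reduction from the deoxygenation.
- It sets out from 20, which LiAlH4 in THF (0 °C → rt) should reduce through its aluminium phenoxide to o-hydroxybenzhydrol F4.
- Catalytic diphenyl phosphate with Hantzsch ester in CH2Cl2 at rt then dehydrates the carbinol to o-quinone methide 23 and reduces it by hydride transfer. This is a known organocatalytic transfer hydrogenation of o-hydroxybenzhydrols.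
- The acid is weak enough to leave ketals and alkene alone, and the route is rejoined at 24.

**Further compounds**
F1 | step 10 | mono-ketal ketone: central ring with C1 aroyl, C2 OH, one (3R,3aR,9aR) arm across C3(CH2)/C4(O), C5 H, C6 OH; benzofuran C2 S | C=C(C)[C@@H]1Cc2cc(C(=O)c3c(O)c4c(cc3O)O[C@@]3(C)OC[C@H](C)[C@H]3C4)ccc2O1
F2 | step 10 | mono-ketal silyloxy ketone: F1 carrying (3R)-2-acetyl-4-(tert-butyldimethylsilyloxy)-3-methylbutyl on C5, acetyl-bearing CH unset | C=C(C)[C@@H]1Cc2cc(C(=O)c3c(O)c4c(c(CC(C(C)=O)[C@@H](C)CO[Si](C)(C)C(C)(C)C)c3O)O[C@@]3(C)OC[C@H](C)[C@H]3C4)ccc2O1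
F3 | step 9 | (4R)-5-hydroxy-4-methyl-3-methylidenepentan-2-one | C=C(C(C)=O)[C@@H](C)CO
F4 | step 12 | o-hydroxybenzhydrol from 20 (bridge CHOH, configuration unset, C2 OH free) | C=C(C)[C@@H]1Cc2cc(C(O)c3c(O)c4c(c5c3O[C@@]3(C)OC[C@H](C)[C@H]3C5)O[C@@]3(C)OC[C@H](C)[C@H]3C4)ccc2O1
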